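**Retrosynthetic overview** (labdane numbering C1–C20 is used in the text)
1. The butenolide comes from a 3-alkylfuran (singlet oxygen, then hydride). C19–OAc and the C3 methylene come from a decalin that carries a C3 ketone and a C19 methyl ester.
2. Key disconnection: cut C9–C10 and draw a bond C4–C10. Ring A (C1–C2–C3–C4–C5–C10) shrinks to a cyclopentanone (C1–C2–C3–C4–C10) fused to a cyclopropane (C4–C5–C10). Ring B opens to a chain that ends in the allylsilane C17–C8=C9.
3. Enabling feature: in ring A the quaternary C4 bears an oxidised one-carbon branch (C19), and only C5–H separates it from the quaternary, methyl-bearing fusion carbon C10. With C3=O and a C19 ester, C4 is a stabilised carbanion leaving group and C10 a tertiary cation site, so C4–C10 can break heterolytically. The C8=C17 methylene of ring B is the footprint of the allylsilane that captures C10.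
4. The bicyclo[3.1.0]hexanone comes from an α-diazo-β-keto ester by enantioselective intramolecular cyclopropanation of the E-C5=C10 alkene. The chain comes from 3-(furan-3-yl)propanal by two Johnson–Claisen rearrangements, which fix both alkene geometries.
5. Ring order: furan (bought); cyclopentanone and cyclopropane together (step 9); ring A by 5→6 expansion and ring B by closure in one step (step 10); butenolide from the furan (step 15).

Key step: step 10

The bis(oxazoline) ligand is used as the antipode that gives the cyclopropane in the drawn absolute configuration. The sense of induction is to be established in a pilot run.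

**Step 1**
Reactants: 1 3-bromofuran; 2 allyl alcohol
Product: 3 3-(furan-3-yl)propanal
Conditions: Pd(OAc)2 (cat.), n-Bu4NCl, NaHCO3, DMF, 50 °C
Reagents that add atoms: none
Why: Heck arylation of allyl alcohol: carbopalladation puts the furyl group on the terminal carbon, and β-hydride elimination toward the carbinol carbon gives an enol that tautomerises to the aldehyde.

**Step 2**
Reactants: 3 3-(furan-3-yl)propanal; 4 (2-bromoallyl)trimethylsilane
Product: 6 5-(furan-3-yl)-2-[(trimethylsilyl)methyl]pent-1-en-3-ol (racemic), via vinyl Grignard reagent 5 (not isolated)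
Conditions: Mg, THF, rt; then 3, −78 → 0 °C; aq NH4Cl
Reagents that add atoms: none
Why: Grignard addition of the 2-metallated allylsilane to an unhindered aldehyde; the carbinol centre forms racemic, which is harmless because step 3 erases it.

**Step 3**
Reactants: 6 5-(furan-3-yl)-2-[(trimethylsilyl)methyl]pent-1-en-3-ol; 7 trimethyl orthoacetate
Product: 9 methyl (4Z)-7-(furan-3-yl)-4-[(trimethylsilyl)methyl]hept-4-enoate, via ketene acetal 8 (not isolated)
Conditions: 7 (excess), EtCO2H (cat.), toluene, 110 °C, removal of MeOH
Reagents that add atoms: none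
Why: Johnson–Claisen rearrangement: in the chair transition state the furylethyl group sits equatorial, so C11 should end trans to C7 and cis to CH2SiMe3 (Z by CIP because of silicon), and the weak acid should spare allylsilane and furan.

**Step 4**
Reactants: 9 methyl (4Z)-7-(furan-3-yl)-4-[(trimethylsilyl)methyl]hept-4-enoate
Product: 10 (4Z)-7-(furan-3-yl)-4-[(trimethylsilyl)methyl]hept-4-enal
Conditions: DIBAL-H, CH2Cl2, −78 °C; Rochelle salt
Reagents that add atoms: none
Why: Partial ester reduction: at −78 °C the tetrahedral aluminium hemiacetal persists and releases the aldehyde only on work-up.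

**Step 5**
Reactants: 10 (4Z)-7-(furan-3-yl)-4-[(trimethylsilyl)methyl]hept-4-enal; 11 isopropenylmagnesium bromide
Product: 12 (6Z)-9-(furan-3-yl)-2-methyl-6-[(trimethylsilyl)methyl]nona-1,6-dien-3-ol (racemic)
Conditions: THF, −78 → 0 °C; aq NH4Cl
Reagents that add atoms: none
Why: Grignard addition to an aldehyde; the racemic carbinol centre is erased in step 6.

**Step 6**
Reactants: 12 (6Z)-9-(furan-3-yl)-2-methyl-6-[(trimethylsilyl)methyl]nona-1,6-dien-3-ol; 7 trimethyl orthoacetate
Product: 14 methyl (4E,8Z)-11-(furan-3-yl)-4-methyl-8-[(trimethylsilyl)methyl]undeca-4,8-dienoate, via ketene acetal 13 (not isolated)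
Conditions: 7 (excess), EtCO2H (cat.), toluene, 110 °C, removal of MeOH
Reagents that add atoms: none
Why: Second Johnson–Claisen rearrangement: the chair transition state with the chain equatorial should give the E-C5=C10 alkene, whose geometry later encodes the trans ring fusion.

**Step 7**
Reactants: 14 methyl (4E,8Z)-11-(furan-3-yl)-4-methyl-8-[(trimethylsilyl)methyl]undeca-4,8-dienoate; 15 methyl acetate
Product: 17 methyl (6E,10Z)-13-(furan-3-yl)-6-methyl-3-oxo-10-[(trimethylsilyl)methyl]trideca-6,10-dienoate, via lithium enolate 16 (not isolated)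
Conditions: LDA, 15, THF, −78 °C; then 14, −78 → 0 °C; AcOH
Reagents that add atoms: none
Why: Crossed Claisen condensation of an unhindered methyl ester with excess ester enolate, driven by deprotonation of the β-keto ester; methoxide is the only alkoxide present, so no ester scrambling can occur.

**Step 8**
Reactants: 17 methyl (6E,10Z)-13-(furan-3-yl)-6-methyl-3-oxo-10-[(trimethylsilyl)methyl]trideca-6,10-dienoate
Product: 18 methyl (6E,10Z)-2-diazo-13-(furan-3-yl)-6-methyl-3-oxo-10-[(trimethylsilyl)methyl]trideca-6,10-dienoate
Conditions: p-ABSA, Et3N, MeCN, 0 °C → rt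
Reagents that add atoms: 4-acetamidobenzenesulfonyl azide (p-ABSA), CC(=O)Nc1ccc(cc1)S(=O)(=O)N=[N+]=[N-]
Why: Regitz diazo transfer to the activated methylene of a β-keto ester under mild amine base, to which alkenes, allylsilane and furan are inert.

**Step 9**
Reactants: 18 methyl (6E,10Z)-2-diazo-13-(furan-3-yl)-6-methyl-3-oxo-10-[(trimethylsilyl)methyl]trideca-6,10-dienoate
Product: 19 methyl (1S,5S,6S)-6-{(3Z)-6-(furan-3-yl)-3-[(trimethylsilyl)methyl]hex-3-en-1-yl}-5-methyl-2-oxobicyclo[3.1.0]hexane-1-carboxylate (side chain exo and cis to the 5-methyl group)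
Conditions: [Cu(MeCN)4]PF6 (cat.), t-Bu-box (cat., antipode giving the (1S,5S,6S) product), toluene, 40 °C, slow addition, high dilution
Reagents that add atoms: none
Why: Enantioselective Cu(I)–bis(oxazoline) intramolecular cyclopropanation of an α-diazo-β-keto ester: syn addition to the E-alkene fixes the relative configuration of C4, C5 and C10, the ligand sets the absolute sense, and five-membered ring closure should outrun attack on the remote allylsilane and furan.

**Step 10**
Reactants: 19 methyl (1S,5S,6S)-6-{(3Z)-6-(furan-3-yl)-3-[(trimethylsilyl)methyl]hex-3-en-1-yl}-5-methyl-2-oxobicyclo[3.1.0]hexane-1-carboxylate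
Product: 21 methyl 15,16-epoxy-3-oxo-ent-labda-8(17),13(16),14-trien-19-oate, via silyl enol ether 20 (not isolated)
Conditions: Sc(OTf)3 (10 mol %), 2,6-di-tert-butyl-4-methylpyridine (cat.), CH2Cl2 (0.01 M), −78 → −20 °C; then MeI, TBAF (THF), −20 °C → rt
Reagents that add atoms: iodomethane, CI
Why: Proposed new method: Sc(III) chelates the C3 ketone and the C19 ester, so C4 becomes a stabilised enolate leaving group and the C4–C10 bond, shared by cyclopropane and cyclopentanone and ending at the fully substituted C10, is polarised; C9 of the allylsilane attacks C10 from the rear of this bond, Me3Si+ leaves C17 to unveil the C8=C17 methylene and passes to the enolate oxygen (20, which frees the catalyst), and fluoride then releases the enolate for C-methylation by MeI in the same flask. The closest known reaction types are the Lewis acid cyclisation of olefinic cyclopropyl ketones, the invertive homo-Michael opening of donor–acceptor cyclopropanes by allylsilanes (Hosomi–Sakurai type), the acid-induced inner-bond cleavage of 5-alkylbicyclo[3.1.0]hexan-2-ones to cyclohexanones, and the epoxide-initiated, allylsilane-terminated polyene cyclisation, of which this step is the all-carbon counterpart. Ring A is not closed but grows from five to six members, because the cyclopentanone C1–C2–C3–C4–C10 takes in the apex carbon C5 when C4–C10 breaks, while ring B closes through the new C9–C10 bond in a chair-like mode that is 6-endo-trig at C8=C9 and exo-tet at C10. C10 is set by inversion at the cyclopropane carbon, which together with the retained C5 turns the E geometry stored in 19 into the trans ring fusion; C9 is set by the chair transition state, in which C11 (trans to C7 on the alkene) becomes equatorial; C4 is set by approach of MeI to the enolate face opposite the axial C10 methyl, which leaves the ester axial. The step needs cleavage of the inner C4–C10 bond rather than the outer C4–C5 bond, and loss of silicon rather than a [3+2] closure: the first is secured by the tertiary, cation-stabilising C10 and by the tether, which lets C9 reach only C10, and the second by the small SiMe3 group and the distance between C4 and C8. The hindered pyridine removes adventitious acid, so allylsilane and furan should survive.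

**Step 11**
Reactants: 21 methyl 15,16-epoxy-3-oxo-ent-labda-8(17),13(16),14-trien-19-oate
Product: 22 15,16-epoxy-ent-labda-8(17),13(16),14-triene-3,19-diol (3-OH equatorial)
Conditions: LiAlH4, THF, 0 °C → reflux; then H2O
Reagents that add atoms: none
Why: Hydride reduction of ester and ketone with LiAlH4: hydride should reach C3 axially, on the face opposite the axial C19 and C20 groups, to give the equatorial alcohol (a centre removed again in step 14), while furan and alkenes are inert.

**Step 12**
Reactants: 22 15,16-epoxy-ent-labda-8(17),13(16),14-triene-3,19-diol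
Product: 23 19-acetoxy-15,16-epoxy-ent-labda-8(17),13(16),14-trien-3-ol
Conditions: Ac2O (1 equiv), pyridine, CH2Cl2, −20 °C
Reagents that add atoms: acetic anhydride, CC(=O)OC(C)=O
Why: Site-selective O-acylation: the primary C19 hydroxyl should react faster than the C3 hydroxyl, which is secondary and flanked by the quaternary C4.

**Step 13**
Reactants: 23 19-acetoxy-15,16-epoxy-ent-labda-8(17),13(16),14-trien-3-ol
Product: 24 19-acetoxy-3-(phenoxythiocarbonyloxy)-15,16-epoxy-ent-labda-8(17),13(16),14-triene
Conditions: PhOC(S)Cl, pyridine, DMAP (cat.), CH2Cl2, rt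
Reagents that add atoms: O-phenyl chlorothionoformate, S=C(Cl)Oc1ccccc1
Why: Thionocarbonate formation with the reactive aryl chlorothionoformate under DMAP catalysis works on hindered secondary alcohols at room temperature, which should also keep the neighbouring acetate from migrating.

**Step 14**
Reactants: 24 19-acetoxy-3-(phenoxythiocarbonyloxy)-15,16-epoxy-ent-labda-8(17),13(16),14-triene
Product: 25 19-acetoxy-15,16-epoxy-ent-labda-8(17),13(16),14-triene
Conditions: Bu3SnH, AIBN (cat.), toluene, 100 °C
Reagents that add atoms: none
Why: Barton–McCombie deoxygenation: the stannyl radical adds to C=S, and the released secondary C3 radical has no alkene within reach and takes hydrogen from the stannane, which erases the auxiliary C3 centre.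

**Step 15**
Reactants: 25 19-acetoxy-15,16-epoxy-ent-labda-8(17),13(16),14-triene
Product: 28 (4R,5S,9R,10S)-19-acetoxy-ent-labda-8(17),13-dien-15,16-olide (target), via furan endoperoxide 26 (not isolated), via hydroxybutenolide 27 (not isolated)
Conditions: O2, hν, tetraphenylporphyrin (cat.), i-Pr2NEt, CH2Cl2, −78 °C → rt; then MeOH, NaBH4, 0 °C; 1 M HCl
Reagents that add atoms: dioxygen, O=O
Why: [4+2] addition of singlet oxygen to the furan, which reacts far faster than the 1,1-disubstituted alkene, then Kornblum–DeLaMare fragmentation in which the hindered base removes the less hindered C15–H and places the carbonyl remote from the alkyl group; borohydride reduces the open aldehyde form, and the hydroxy acid lactonises to the β-substituted butenolide without touching the acetate.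

**Compound list**
1 | 3-bromofuran | Brc1ccoc1 | starting material
2 | allyl alcohol | C=CCO | starting material
3 | 3-(furan-3-yl)propanal | O=CCCc1ccoc1 | intermediate
4 | (2-bromoallyl)trimethylsilane | C=C(Br)C[Si](C)(C)C | starting material
5 | [1-(trimethylsilylmethyl)vinyl]magnesium bromide | C=C(C[Si](C)(C)C)[Mg]Br | intermediate
6 | 5-(furan-3-yl)-2-[(trimethylsilyl)methyl]pent-1-en-3-ol (racemic) | C=C(C[Si](C)(C)C)C(O)CCc1ccoc1 | intermediate
7 | trimethyl orthoacetate | CC(OC)(OC)OC | starting material
8 | methyl ketene acetal of 6 | C=C(OC)OC(CCc1ccoc1)C(=C)C[Si](C)(C)C | intermediate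
9 | methyl (4Z)-7-(furan-3-yl)-4-[(trimethylsilyl)methyl]hept-4-enoate | COC(=O)CC/C(C[Si](C)(C)C)=C/CCc1ccoc1 | intermediate
10 | (4Z)-7-(furan-3-yl)-4-[(trimethylsilyl)methyl]hept-4-enal | O=CCC/C(C[Si](C)(C)C)=C/CCc1ccoc1 | intermediate
11 | isopropenylmagnesium bromide | C=C(C)[Mg]Br | starting material
12 | (6Z)-9-(furan-3-yl)-2-methyl-6-[(trimethylsilyl)methyl]nona-1,6-dien-3-ol (racemic) | C=C(C)C(O)CC/C(C[Si](C)(C)C)=C/CCc1ccoc1 | intermediate
13 | methyl ketene acetal of 12 | C=C(OC)OC(C(C)=C)CC/C(C[Si](C)(C)C)=C/CCc1ccoc1 | intermediate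
14 | methyl (4E,8Z)-11-(furan-3-yl)-4-methyl-8-[(trimethylsilyl)methyl]undeca-4,8-dienoate | COC(=O)CC/C(C)=C/CC/C(C[Si](C)(C)C)=C/CCc1ccoc1 | intermediate
15 | methyl acetate | COC(C)=O | starting material
16 | lithium enolate of methyl acetate | C=C(OC)O[Li] | intermediate
17 | methyl (6E,10Z)-13-(furan-3-yl)-6-methyl-3-oxo-10-[(trimethylsilyl)methyl]trideca-6,10-dienoate | COC(=O)CC(=O)CC/C(C)=C/CC/C(C[Si](C)(C)C)=C/CCc1ccoc1 | intermediate
18 | methyl (6E,10Z)-2-diazo-13-(furan-3-yl)-6-methyl-3-oxo-10-[(trimethylsilyl)methyl]trideca-6,10-dienoate | COC(=O)C(=[N+]=[N-])C(=O)CC/C(C)=C/CC/C(C[Si](C)(C)C)=C/CCc1ccoc1 | intermediate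
19 | methyl (1S,5S,6S)-6-{(3Z)-6-(furan-3-yl)-3-[(trimethylsilyl)methyl]hex-3-en-1-yl}-5-methyl-2-oxobicyclo[3.1.0]hexane-1-carboxylate | COC(=O)[C@]12C(=O)CC[C@@]1(C)[C@@H]2CC/C(C[Si](C)(C)C)=C/CCc1ccoc1 | intermediate
20 | methyl 15,16-epoxy-3-(trimethylsilyloxy)-18-nor-ent-labda-3,8(17),13(16),14-tetraen-19-oate | C=C1CC[C@@H]2C(C(=O)OC)=C(O[Si](C)(C)C)CC[C@@]2(C)[C@@H]1CCc1ccoc1 | intermediate
21 | methyl 15,16-epoxy-3-oxo-ent-labda-8(17),13(16),14-trien-19-oate (ester axial and cis to the C10 methyl) | C=C1CC[C@@H]2[C@](C)(C(=O)OC)C(=O)CC[C@@]2(C)[C@@H]1CCc1ccoc1 | intermediate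
22 | 15,16-epoxy-ent-labda-8(17),13(16),14-triene-3,19-diol (3-OH equatorial) | C=C1CC[C@@H]2[C@](C)(CO)[C@H](O)CC[C@@]2(C)[C@@H]1CCc1ccoc1 | intermediate
23 | 19-acetoxy-15,16-epoxy-ent-labda-8(17),13(16),14-trien-3-ol | C=C1CC[C@@H]2[C@](C)(COC(C)=O)[C@H](O)CC[C@@]2(C)[C@@H]1CCc1ccoc1 | intermediate
24 | 19-acetoxy-3-(phenoxythiocarbonyloxy)-15,16-epoxy-ent-labda-8(17),13(16),14-triene | C=C1CC[C@@H]2[C@](C)(COC(C)=O)[C@H](OC(=S)Oc3ccccc3)CC[C@@]2(C)[C@@H]1CCc1ccoc1 | intermediate
25 | 19-acetoxy-15,16-epoxy-ent-labda-8(17),13(16),14-triene | C=C1CC[C@@H]2[C@](C)(COC(C)=O)CCC[C@@]2(C)[C@@H]1CCc1ccoc1 | intermediate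
26 | furan endoperoxide of 25 (2,3,7-trioxabicyclo[2.2.1]hept-5-ene) | C=C1CC[C@@H]2[C@](C)(COC(C)=O)CCC[C@@]2(C)[C@@H]1CCC1=CC2OOC1O2 | intermediate
27 | 19-acetoxy-16-hydroxy-ent-labda-8(17),13-dien-15,16-olide (C16 epimers) | C=C1CC[C@@H]2[C@](C)(COC(C)=O)CCC[C@@]2(C)[C@@H]1CCC1=CC(=O)OC1O | intermediate
28 | (4R,5S,9R,10S)-19-acetoxy-ent-labda-8(17),13-dien-15,16-olide, CNP0189477.2 | C=C1CC[C@@H]2[C@](C)(COC(C)=O)CCC[C@@]2(C)[C@@H]1CCC1=CC(=O)OC1 | target

**Total step count:** 15. **Longest linear sequence:** 15 steps (1 → 28). All other building blocks (2, 4, 7, 11, 15) are bought.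

**Steps most likely to fail**

Step 10 (proposed new method).
- Risk: the polarised cyclopropane may ionise without being captured. Possible outcomes are proton loss next to C10 or O-closure to a dihydrofuran.
- Risk: it may open stepwise, so the stereochemical information at C10 is lost. The later methylation may also show poor facial or C/O selectivity.
- Fallback: ring expansion and ring closure are separated, using known reactions only.
- From 19, Lewis acid-catalysed methanolysis (Yb(OTf)3, MeOH, rt) should open the same inner bond with inversion. This gives the ring-expanded methyl 6-{(3Z)-6-(furan-3-yl)-3-[(trimethylsilyl)methyl]hex-3-en-1-yl}-5-methoxy-5-methyl-2-oxocyclohexane-1-carboxylate F1.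
- BF3·OEt2 in CH2Cl2 at −78 °C then ionises the tertiary ether. An intramolecular Hosomi–Sakurai alkylation through the chair closes ring B to methyl 15,16-epoxy-3-oxo-18-nor-ent-labda-8(17),13(16),14-trien-19-oate F2.
- K2CO3/MeI in acetone methylates C4 and returns to the route at 21.

Step 9.
- Risk: the catalyst may discriminate poorly between the alkene faces of this acceptor/acceptor carbenoid, or the carbenoid may leak to the remote allylsilane or furan.
- Fallback: stereocontrol is moved from catalysis to resolution.
- From 18, Rh2(OAc)4 in CH2Cl2 under high dilution gives the racemate, that is 19 together with its mirror image ent-19 F3.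
- Preparative SFC on a chiral stationary phase separates the two, and the route is rejoined at 19.

Step 12.
- Risk: acylation may run on to the diacetate, or the acetyl group may migrate from O19 to O3 before or during thiocarbonylation.
- Fallback: the two hydroxyl groups are tied together instead of being told apart.
- From 22, 1,1′-thiocarbonyldiimidazole (toluene, 80 °C) closes the six-membered 3,19-O-thiocarbonyl-15,16-epoxy-ent-labda-8(17),13(16),14-triene-3,19-diol F4.
- Bu3SnH/AIBN cleaves it at the C3–O bond, which gives the more stable secondary radical. Basic hydrolysis of the remaining thiolcarbonate gives 15,16-epoxy-ent-labda-8(17),13(16),14-trien-19-ol F5.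
- Ac2O/pyridine then returns to the route at 25.

**Further compounds**
F1 | step 10 | methyl 6-{(3Z)-6-(furan-3-yl)-3-[(trimethylsilyl)methyl]hex-3-en-1-yl}-5-methoxy-5-methyl-2-oxocyclohexane-1-carboxylate | COC(=O)C1C(=O)CC[C@@](C)(OC)[C@@H]1CC/C(C[Si](C)(C)C)=C/CCc1ccoc1
F2 | step 10 | methyl 15,16-epoxy-3-oxo-18-nor-ent-labda-8(17),13(16),14-trien-19-oate | C=C1CC[C@@H]2C(C(=O)OC)C(=O)CC[C@@]2(C)[C@@H]1CCc1ccoc1
F3 | step 9 | ent-19, methyl (1R,5R,6R)-6-{(3Z)-6-(furan-3-yl)-3-[(trimethylsilyl)methyl]hex-3-en-1-yl}-5-methyl-2-oxobicyclo[3.1.0]hexane-1-carboxylate | COC(=O)[C@@]12C(=O)CC[C@]1(C)[C@H]2CC/C(C[Si](C)(C)C)=C/CCc1ccoc1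
F4 | step 12 | 3,19-O-thiocarbonyl-15,16-epoxy-ent-labda-8(17),13(16),14-triene-3,19-diol | C=C1CC[C@@H]2[C@]3(C)COC(=S)O[C@@H]3CC[C@@]2(C)[C@@H]1CCc1ccoc1
F5 | step 12 | 15,16-epoxy-ent-labda-8(17),13(16),14-trien-19-ol | C=C1CC[C@@H]2[C@](C)(CO)CCC[C@@]2(C)[C@@H]1CCc1ccoc1
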